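**Retrosynthetic overview**

1. The target is a 6,7-seco-ent-kaurane. Ring A (C1–C5, C10) and the bicyclo[3.2.1]octane (rings C and D) are joined only through the oxepane C5–C6–O–C7–C8–C9–C10, so cutting O–C7 and C9–C10 of that ring gives two ten-carbon halves: (S)-α-cyclogeranic acid 4 and bis-triflate 18.
2. The feature that allows this union: C6 can be a carboxylate; C7 is a neopentyl CH2 on quaternary C8, so its triflate can only be substituted; C9 is the only enolisable side of a ketone next to C8, which gives one regiodefined vinyl triflate; and the C10=C1 alkene of the cyclogeranate sits next to the tethering carbon C5, so a 7-exo Heck closure makes quaternary C10 and leaves C1=C2 for the diacetate.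
3. Ring order: ring C (cyclohexanone 5, C8 set by asymmetric alkylation), then ring D (vinyl-radical closure C16–C13). Ring A comes from acid cyclisation of geranic acid. The oxepane closes as a lactone in the key step, and the epoxide is made last.
4. Endgame: inversion of C5 by enolate protonation, C1=C2 to the 1,2-dione and then to the 1α,2α-diol, reductive acetylation of the lactone, C15 ketone, 9α,11α-epoxidation, anomeric deacetylation.

Key step: step 14

Remark: atom numbers are those of ent-kaurane (ring A C1–C5, C10; C6 and C7 in the oxepane; ring C C8, C9, C11–C14; ring D C8, C14, C13, C16, C15; C17 on C16; C20 on C10). α is the face of ring A that carries C20 in the target. On ring D, exo is the side of the one-carbon bridge C14 and endo the side of the bridge C9–C11–C12.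
Remark: the route is written for the 1-phenylethylamine enantiomer whose less soluble salt with rac-2 contains the (S)-acid.
Remark: the spiro ammonium catalyst of step 4 is defined as the enantiomer that gives (R)-7.
Remark: it is assumed that the C6 configuration of the target is the thermodynamically favoured lactol anomer, so it is left to equilibrate in step 23.

**Route**

Step 1
Reactants: 1 geranic acid
Product: 2 rac-α-cyclogeranic acid
Conditions: 85% H3PO4, toluene, 80 °C
Reagents that add atoms: none
Why: Brønsted acid cation–olefin cyclisation, in which the tertiary cation from the C6=C7 alkene is captured by C2 of the unsaturated acid and proton loss places the ring alkene out of conjugation; the one stereocentre is formed racemic.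

Step 2
Reactants: 2 rac-α-cyclogeranic acid
Product: 3 1-phenylethylammonium (S)-α-cyclogeranate
Conditions: 1-phenylethylamine (0.5 equiv, enantiomer that crystallises with the (S)-acid), acetone, 50 → 5 °C, two recrystallisations
Reagents that add atoms: 1-phenylethylamine, CC(N)c1ccccc1
Why: classical resolution by crystallisation of the less soluble diastereomeric salt, which fixes the C5 configuration that later directs the key step.

Step 3
Reactants: 3 1-phenylethylammonium (S)-α-cyclogeranate
Product: 4 (S)-α-cyclogeranic acid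
Conditions: 1 M HCl, Et2O, 23 °C
Reagents that add atoms: none
Why: simple acid–base liberation of the carboxylic acid, with no epimerisation because the β,γ-unsaturated acid is not enolised in cold dilute acid.

Step 4
Reactants: 5 tert-butyl 2-oxocyclohexane-1-carboxylate; 6 2,3-dibromopropene
Product: 7 tert-butyl (1R)-1-(2-bromoprop-2-en-1-yl)-2-oxocyclohexane-1-carboxylate
Conditions: homochiral N-spiro bis(binaphthyl)ammonium bromide with 3,4,5-trifluorophenyl groups (1 mol %, enantiomer giving (R)-7), CsOH·H2O, toluene, −40 °C
Reagents that add atoms: none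
Why: asymmetric phase-transfer alkylation of a cyclic β-keto ester, in which the chiral ammonium enolate ion pair exposes one enolate face to the allylic bromide and so sets quaternary C8.

Step 5
Reactants: 7 tert-butyl (1R)-1-(2-bromoprop-2-en-1-yl)-2-oxocyclohexane-1-carboxylate
Product: 8 tert-butyl (1R)-1-(2-bromoprop-2-en-1-yl)-2-oxocyclohex-3-ene-1-carboxylate
Conditions: IBX (2.5 equiv), DMSO–fluorobenzene, 70 °C
Reagents that add atoms: none
Why: IBX dehydrogenation of a ketone to its enone, regiospecific because the quaternary C8 leaves C11 as the only enolisable position.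

Step 6
Reactants: 8 tert-butyl (1R)-1-(2-bromoprop-2-en-1-yl)-2-oxocyclohex-3-ene-1-carboxylate
Product: 9 tert-butyl (1R)-1-(2-bromoprop-2-en-1-yl)-2-[(tert-butyldimethylsilyl)oxy]cyclohexa-2,4-diene-1-carboxylate
Conditions: t-BuMe2SiOTf, Et3N, CH2Cl2, 0 °C
Reagents that add atoms: tert-butyldimethylsilyl triflate, CC(C)(C)[Si](C)(C)OS(=O)(=O)C(F)(F)F
Why: soft enolisation of an enone that has only γ-hydrogens (at C13) gives the linear 2-silyloxy-1,3-diene, which moves an alkene to C12=C13 for the ring D closure.

Step 7
Reactants: 9 tert-butyl (1R)-1-(2-bromoprop-2-en-1-yl)-2-[(tert-butyldimethylsilyl)oxy]cyclohexa-2,4-diene-1-carboxylate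
Product: 11 tert-butyl (1R,5R)-6-methylidene-2-oxobicyclo[3.2.1]octane-1-carboxylate, via silyl enol ether 10 (not isolated)
Conditions: Bu3SnH, AIBN, benzene, 80 °C (slow addition); then 1 M HCl, THF, 23 °C
Reagents that add atoms: none
Why: Stork-type vinyl radical cyclisation, 5-exo-trig onto the diene terminus C13 (attack at C11 would be 5-endo), followed by reduction of the allyl radical at C12 and acid hydrolysis of the enol ether; the bridge can only form cis, so C13 follows from C8.

Step 8
Reactants: 11 tert-butyl (1R,5R)-6-methylidene-2-oxobicyclo[3.2.1]octane-1-carboxylate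
Product: 12 tert-butyl (1R,5R)-7-exo-hydroxy-6-methylidene-2-oxobicyclo[3.2.1]octane-1-carboxylate
Conditions: SeO2 (0.5 equiv), t-BuOOH, CH2Cl2, 23 °C
Reagents that add atoms: selenium dioxide, O=[Se]=O; tert-butyl hydroperoxide, CC(C)(C)OO
Why: SeO2 allylic oxidation (ene reaction, then [2,3]-shift) at C15, the only allylic CH2 since the bridgehead C13–H cannot take part, with oxygen delivered from the open exo face.

Step 9
Reactants: 12 tert-butyl (1R,5R)-7-exo-hydroxy-6-methylidene-2-oxobicyclo[3.2.1]octane-1-carboxylate
Product: 13 tert-butyl (1R,5R)-7-exo-hydroxy-6-endo-methyl-2-oxobicyclo[3.2.1]octane-1-carboxylate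
Conditions: H2 (1 atm), [Ir(cod)(PCy3)(py)]PF6 (5 mol %), CH2Cl2, 23 °C
Reagents that add atoms: none
Why: hydroxyl-directed homogeneous hydrogenation delivers hydrogen to the exo face, syn to the C15 hydroxyl, so the C16 methyl becomes endo as in the target.

Step 10
Reactants: 13 tert-butyl (1R,5R)-7-exo-hydroxy-6-endo-methyl-2-oxobicyclo[3.2.1]octane-1-carboxylate
Product: 14 tert-butyl (1R,5R)-6-endo-methyl-2-oxo-7-exo-(triethylsilyloxy)bicyclo[3.2.1]octane-1-carboxylate
Conditions: Et3SiOTf, 2,6-lutidine, CH2Cl2, −78 °C
Reagents that add atoms: triethylsilyl triflate, CC[Si](CC)(CC)OS(=O)(=O)C(F)(F)F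
Why: silylation with a hindered base at low temperature caps the β-hydroxy ketone before any retro-aldol opening can scramble C15 and C16.

Step 11
Reactants: 14 tert-butyl (1R,5R)-6-endo-methyl-2-oxo-7-exo-(triethylsilyloxy)bicyclo[3.2.1]octane-1-carboxylate
Product: 16 tert-butyl (1R,5R)-6-endo-methyl-7-exo-(triethylsilyloxy)-2-(trifluoromethylsulfonyloxy)bicyclo[3.2.1]oct-2-ene-1-carboxylate, via potassium enolate 15 (not isolated)
Conditions: KN(SiMe3)2, THF, −78 °C; then PhNTf2, −78 → 0 °C
Reagents that add atoms: N-phenylbis(trifluoromethanesulfonimide), FC(F)(F)S(=O)(=O)N(c1ccccc1)S(=O)(=O)C(F)(F)F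
Why: enolate O-triflation, regiospecific for C9=C11 because C8 is quaternary.

Step 12
Reactants: 16 vinyl triflate tert-butyl ester
Product: 17 primary alcohol (C7–OH) of the vinyl triflate
Conditions: i-Bu2AlH (4 equiv), CH2Cl2, −78 → 0 °C
Reagents that add atoms: none
Why: hydride reduction of the ester to the neopentyl carbinol; vinyl triflates and silyl ethers tolerate i-Bu2AlH.

Step 13
Reactants: 17 primary alcohol (C7–OH) of the vinyl triflate
Product: 18 bis-triflate (C7 alkyl triflate, C9 vinyl triflate)
Conditions: Tf2O, 2,6-lutidine, CH2Cl2, −78 °C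
Reagents that add atoms: triflic anhydride, O=S(=O)(OS(=O)(=O)C(F)(F)F)C(F)(F)F
Why: O-sulfonylation of a primary alcohol; the neopentyl triflate should be isolable because it has no β-hydrogen and cannot ionise.

Step 14
Reactants: 4 (S)-α-cyclogeranic acid; 18 bis-triflate
Product: 20 cis-fused tetracyclic lactone (5-epi series), via ester 19 (not isolated)
Conditions: Cs2CO3 (0.55 equiv), Pd(OAc)2 (10 mol %), PPh3 (25 mol %), 1,2,2,6,6-pentamethylpiperidine, DMF (0.01 M), 23 → 85 °C
Reagents that add atoms: none
Why: The caesium carboxylate of 4 displaces the primary triflate at C7 (SN2 at a carbon that can neither eliminate nor ionise, while the vinyl triflate is inert to O-nucleophiles) to give ester 19; its vinyl triflate then adds oxidatively to zerovalent palladium, the alkenylpalladium inserts into the tethered C10=C1 alkene, and syn β-hydride elimination towards C2 releases the C1=C2 alkene. The closest precedent is the intramolecular Heck reaction of alkenyl triflates with trisubstituted cycloalkenes that creates quaternary carbons, run here in tandem with a carboxylate alkylation. The seven-membered lactone closes in the 7-exo-trig mode, with C9 going to the methyl-bearing C10 and palladium to C1. C10 is the only new stereocentre: the ester at C5 sits pseudoaxial to avoid allylic 1,2-strain with the C10 methyl and can reach only its own (β) face, so C9 enters cis to C6 and the methyl becomes α, while C8 and C13 of 18 are untouched. The step needs 7-exo rather than 8-endo insertion, favoured by the short four-atom tether, and elimination to C1=C2 only, secured because C10 is quaternary and C2 carries the only β-hydrogens.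

Step 15
Reactants: 20 cis-fused tetracyclic lactone (5-epi series)
Product: 22 trans-fused tetracyclic lactone, via lithium enolate 21 (not isolated)
Conditions: LiN(i-Pr)2, THF, −78 °C; then AcOH, −78 °C
Reagents that add atoms: none
Why: kinetic protonation of the lactone enolate along the axial direction from the β face, away from C20 and the axial C4 methyl, should place H5 β and C6 α (equatorial), which is the C5 configuration of the target.

Step 16
Reactants: 22 trans-fused tetracyclic lactone
Product: 23 1β,2β-diol lactone
Conditions: OsO4 (5 mol %), N-methylmorpholine N-oxide, acetone–H2O, 23 °C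
Reagents that add atoms: N-methylmorpholine N-oxide, C[N+]1([O-])CCOCC1; water, O; osmium tetroxide (catalytic oxygen carrier), O=[Os](=O)(=O)=O
Why: Upjohn dihydroxylation, selective for the cis-disubstituted C1=C2 over the trisubstituted C9=C11 that lies between two quaternary carbons; the facial sense does not matter because both carbinols are oxidised next.

Step 17
Reactants: 23 1β,2β-diol lactone
Product: 24 1,2-dione lactone (largely as its C2 enol)
Conditions: (COCl)2, DMSO, CH2Cl2, −78 °C; then Et3N, −78 → 0 °C
Reagents that add atoms: none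
Why: double Swern oxidation of a vicinal diol without C–C cleavage, which erases the wrongly placed carbinol centres.

Step 18
Reactants: 24 1,2-dione lactone
Product: 25 1α,2α-diol lactone
Conditions: NaBH4, MeOH–CH2Cl2, −20 → 0 °C
Reagents that add atoms: none
Why: both hydrides should arrive from the β face, because the α face of C1 and C2 is shielded by the syn-axial C20 and C4 methyl groups, giving the cis-diol with the C1 hydroxyl equatorial and the C2 hydroxyl axial; the lactone is not reduced by NaBH4 at this temperature.

Step 19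
Reactants: 25 1α,2α-diol lactone
Product: 27 1α,2α-diacetoxy lactol acetate (C6 anomeric mixture), via aluminium lactolate 26 (not isolated)
Conditions: i-Bu2AlH (4 equiv), CH2Cl2, −78 °C; then pyridine, DMAP, Ac2O, −78 → 23 °C
Reagents that add atoms: acetic anhydride, CC(=O)OC(C)=O
Why: reductive acetylation (Rychnovsky-type), in which the aluminium hemiacetal from the lactone is acetylated in situ before it can open or be reduced further, while the two aluminium alkoxides of the diol are acetylated in the same pot.

Step 20
Reactants: 27 1α,2α-diacetoxy lactol acetate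
Product: 28 15-exo-alcohol triacetate
Conditions: HF·pyridine, THF, 0 → 23 °C
Reagents that add atoms: none
Why: fluoride cleavage of the triethylsilyl ether under buffered conditions that leave the secondary acetates and the anomeric acetate intact.

Step 21
Reactants: 28 15-exo-alcohol triacetate
Product: 29 15-ketone triacetate
Conditions: Dess–Martin periodinane, NaHCO3, CH2Cl2, 23 °C
Reagents that add atoms: none
Why: non-basic oxidation of the hindered secondary alcohol, so the epimerisable C16 endo-methyl centre next to the new ketone is not disturbed; the lactol is still masked as its acetate and cannot be oxidised to the lactone.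

Step 22
Reactants: 29 15-ketone triacetate
Product: 30 9α,11α-epoxide triacetate
Conditions: mCPBA, NaHCO3, CH2Cl2, 0 °C
Reagents that add atoms: meta-chloroperoxybenzoic acid, OOC(=O)c1cccc(Cl)c1
Why: Prilezhaev epoxidation of the only remaining alkene from the exo (α) face of the bicyclo[3.2.1]octene, away from the C15–C16 bridge, which sets C9 and C11.

Step 23
Reactants: 30 9α,11α-epoxide triacetate
Product: 31 target lactol CNP0210140.1
Conditions: Bu3SnOMe, THF, 50 °C; aqueous work-up
Reagents that add atoms: none
Why: tin alkoxide transesterification is selective for the acetal-type (anomeric) acetate over the two hindered secondary acetates, and the freed lactol should settle to its stable anomer.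

**Compound list**

1 | geranic acid, (2E)-3,7-dimethylocta-2,6-dienoic acid | CC(C)=CCC/C(C)=C/C(=O)O | starting material
2 | rac-α-cyclogeranic acid, rac-2,6,6-trimethylcyclohex-2-ene-1-carboxylic acid | CC1=CCCC(C)(C)C1C(=O)O | intermediate
3 | 1-phenylethylammonium (S)-2,6,6-trimethylcyclohex-2-ene-1-carboxylate (one diastereomer; the structures do not show the hand of the amine) | CC([NH3+])c1ccccc1.CC1=CCCC(C)(C)[C@@H]1C(=O)[O-] | intermediate
4 | (S)-α-cyclogeranic acid, (1S)-2,6,6-trimethylcyclohex-2-ene-1-carboxylic acid | CC1=CCCC(C)(C)[C@@H]1C(=O)O | intermediate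
5 | tert-butyl 2-oxocyclohexane-1-carboxylate | CC(C)(C)OC(=O)C1CCCCC1=O | starting material
6 | 2,3-dibromopropene | BrCC(Br)=C | starting material
7 | tert-butyl (1R)-1-(2-bromoprop-2-en-1-yl)-2-oxocyclohexane-1-carboxylate | CC(C)(C)OC(=O)[C@@]1(CC(Br)=C)CCCCC1=O | intermediate
8 | tert-butyl (1R)-1-(2-bromoprop-2-en-1-yl)-2-oxocyclohex-3-ene-1-carboxylate | CC(C)(C)OC(=O)[C@@]1(CC(Br)=C)CCC=CC1=O | intermediate
9 | tert-butyl (1R)-1-(2-bromoprop-2-en-1-yl)-2-[(tert-butyldimethylsilyl)oxy]cyclohexa-2,4-diene-1-carboxylate | CC(C)(C)OC(=O)[C@@]1(CC(Br)=C)CC=CC=C1O[Si](C)(C)C(C)(C)C | intermediate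
10 | tert-butyl (1R,5R)-2-[(tert-butyldimethylsilyl)oxy]-6-methylidenebicyclo[3.2.1]oct-2-ene-1-carboxylate (not isolated) | CC(C)(C)OC(=O)[C@@]12C[C@@H](CC=C1O[Si](C)(C)C(C)(C)C)C(=C)C2 | intermediate
11 | tert-butyl (1R,5R)-6-methylidene-2-oxobicyclo[3.2.1]octane-1-carboxylate | CC(C)(C)OC(=O)[C@@]12C[C@@H](CCC1=O)C(=C)C2 | intermediate
12 | tert-butyl (1R,5R)-7-exo-hydroxy-6-methylidene-2-oxobicyclo[3.2.1]octane-1-carboxylate | CC(C)(C)OC(=O)[C@@]12C[C@@H](CCC1=O)C(=C)[C@@H]2O | intermediate
13 | tert-butyl (1R,5R)-7-exo-hydroxy-6-endo-methyl-2-oxobicyclo[3.2.1]octane-1-carboxylate | CC(C)(C)OC(=O)[C@@]12C[C@@H](CCC1=O)[C@@H](C)[C@@H]2O | intermediate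
14 | tert-butyl (1R,5R)-6-endo-methyl-2-oxo-7-exo-(triethylsilyloxy)bicyclo[3.2.1]octane-1-carboxylate | CC(C)(C)OC(=O)[C@@]12C[C@@H](CCC1=O)[C@@H](C)[C@@H]2O[Si](CC)(CC)CC | intermediate
15 | potassium enolate of 14, C9=C11 (not isolated) | [K+].CC(C)(C)OC(=O)[C@@]12C[C@@H](CC=C1[O-])[C@@H](C)[C@@H]2O[Si](CC)(CC)CC | intermediate
16 | tert-butyl (1R,5R)-6-endo-methyl-7-exo-(triethylsilyloxy)-2-(trifluoromethylsulfonyloxy)bicyclo[3.2.1]oct-2-ene-1-carboxylate | CC(C)(C)OC(=O)[C@@]12C[C@@H](CC=C1OS(=O)(=O)C(F)(F)F)[C@@H](C)[C@@H]2O[Si](CC)(CC)CC | intermediate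
17 | 1-(hydroxymethyl)-6-endo-methyl-7-exo-(triethylsilyloxy)bicyclo[3.2.1]oct-2-en-2-yl triflate, ring configuration as in 16 | OC[C@@]12C[C@@H](CC=C1OS(=O)(=O)C(F)(F)F)[C@@H](C)[C@@H]2O[Si](CC)(CC)CC | intermediate
18 | bis-triflate: the triflate ester of the C7 hydroxyl of 17 | FC(F)(F)S(=O)(=O)OC[C@@]12C[C@@H](CC=C1OS(=O)(=O)C(F)(F)F)[C@@H](C)[C@@H]2O[Si](CC)(CC)CC | intermediate
19 | ester of acid 4 with the C7 hydroxyl of 17, C9 vinyl triflate intact (not isolated) | CC1=CCCC(C)(C)[C@@H]1C(=O)OC[C@@]23C[C@@H](CC=C2OS(=O)(=O)C(F)(F)F)[C@@H](C)[C@@H]3O[Si](CC)(CC)CC | intermediate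
20 | cis-fused lactone: 15-exo-(triethylsilyloxy)-6,7-seco-ent-kaura-1,9(11)-dien-6,7-olide, 5-epi (H5 α, C6 and C9 both β, C20 α) | C1CC(C)(C)[C@@H]2C(=O)OC[C@@]34C[C@@H](CC=C3[C@]2(C)C=1)[C@@H](C)[C@@H]4O[Si](CC)(CC)CC | intermediate
21 | lithium enolate of lactone 20, C5=C6 (not isolated) | [Li+].C1CC(C)(C)C2=C([O-])OC[C@@]34C[C@@H](CC=C3[C@]2(C)C=1)[C@@H](C)[C@@H]4O[Si](CC)(CC)CC | intermediate
22 | trans-fused lactone: 15-exo-(triethylsilyloxy)-6,7-seco-ent-kaura-1,9(11)-dien-6,7-olide (H5 β, C6 α) | C1CC(C)(C)[C@H]2C(=O)OC[C@@]34C[C@@H](CC=C3[C@]2(C)C=1)[C@@H](C)[C@@H]4O[Si](CC)(CC)CC | intermediate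
23 | 1β,2β-dihydroxy-15-exo-(triethylsilyloxy)-6,7-seco-ent-kaur-9(11)-en-6,7-olide | O[C@@H]1CC(C)(C)[C@H]2C(=O)OC[C@@]34C[C@@H](CC=C3[C@]2(C)[C@@H]1O)[C@@H](C)[C@@H]4O[Si](CC)(CC)CC | intermediate
24 | 1,2-dioxo-15-exo-(triethylsilyloxy)-6,7-seco-ent-kaur-9(11)-en-6,7-olide, drawn as the diketone | O=C1CC(C)(C)[C@H]2C(=O)OC[C@@]34C[C@@H](CC=C3[C@]2(C)C1=O)[C@@H](C)[C@@H]4O[Si](CC)(CC)CC | intermediate
25 | 1α,2α-dihydroxy-15-exo-(triethylsilyloxy)-6,7-seco-ent-kaur-9(11)-en-6,7-olide | O[C@H]1CC(C)(C)[C@H]2C(=O)OC[C@@]34C[C@@H](CC=C3[C@]2(C)[C@H]1O)[C@@H](C)[C@@H]4O[Si](CC)(CC)CC | intermediate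
26 | lactol triol from 25, present as its aluminium alkoxides and drawn neutral, C6 unassigned (not isolated) | O[C@H]1CC(C)(C)[C@H]2C(O)OC[C@@]34C[C@@H](CC=C3[C@]2(C)[C@H]1O)[C@@H](C)[C@@H]4O[Si](CC)(CC)CC | intermediate
27 | 1α,2α-diacetoxy lactol acetate (C6–OAc, anomeric mixture), 15-exo-OSiEt3, C9=C11 | CC(=O)O[C@H]1CC(C)(C)[C@H]2C(OC(C)=O)OC[C@@]34C[C@@H](CC=C3[C@]2(C)[C@H]1OC(C)=O)[C@@H](C)[C@@H]4O[Si](CC)(CC)CC | intermediate
28 | 15-exo-alcohol of 27 | CC(=O)O[C@H]1CC(C)(C)[C@H]2C(OC(C)=O)OC[C@@]34C[C@@H](CC=C3[C@]2(C)[C@H]1OC(C)=O)[C@@H](C)[C@@H]4O | intermediate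
29 | 15-ketone triacetate (16-endo-methyl, C9=C11) | CC(=O)O[C@H]1CC(C)(C)[C@H]2C(OC(C)=O)OC[C@@]34C[C@@H](CC=C3[C@]2(C)[C@H]1OC(C)=O)[C@@H](C)C4=O | intermediate
30 | 9α,11α-epoxide of 29 | CC(=O)O[C@H]1CC(C)(C)[C@H]2C(OC(C)=O)OC[C@@]34C[C@@H](C[C@H]5O[C@]53[C@]2(C)[C@H]1OC(C)=O)[C@@H](C)C4=O | intermediate
31 | CNP0210140.1 | CC(=O)O[C@H]1CC(C)(C)[C@H]2[C@H](O)OC[C@@]34C[C@@H](C[C@H]5O[C@]53[C@]2(C)[C@H]1OC(C)=O)[C@@H](C)C4=O | target

**Step count and risks**

Total step count: 23. Longest linear sequence: 20 steps (steps 4–23, from 5 and 6 to 31); the ring A branch is 3 steps.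

Steps most likely to fail:

1. Step 14. What may go wrong: slow substitution at the neopentyl carbon, so that the vinyl triflate is lost by hydrolysis or reduction before the tether is in place; insertion in the 8-endo sense or on the alkene face anti to C6; palladium hydride re-addition that moves the new alkene from C1=C2 to C2=C3. Fallback: the two bond formations are separated and the control element is changed. Acid 4 and alcohol 17 are joined by a Mitsunobu esterification (PPh3, diisopropyl azodicarboxylate, toluene), which forms the same O–C7 bond through an alkoxyphosphonium ion and gives ester 19 as an isolated compound. The ring is then closed in a separate silver-promoted cationic Heck reaction (Pd(OAc)2, whichever BINAP enantiomer gives 20, Ag3PO4, N-methylpyrrolidinone, 60 °C), in which the ligand rather than the tether selects the alkene face and the silver salt suppresses alkene migration. The fallback sets out from 4 and 17 and comes back at 20; it makes no compound outside the list (F0).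

2. Step 7. What may go wrong: reduction of the vinyl radical before it cyclises, or hydrogen transfer to C9 instead of C12 of the allyl radical, which would leave an allylic silyl ether that does not hydrolyse to the ketone. Fallback: a polar, palladium-mediated closure instead of the radical one. Dienol ether 9 is treated with Pd(PPh3)4 and CsF in 1,4-dioxane at 90 °C, so that the alkenylpalladium from the vinyl bromide couples with the fluoride-released dienolate at its terminus C13, giving the enone tert-butyl (1R,5S)-6-methylidene-2-oxobicyclo[3.2.1]oct-3-ene-1-carboxylate F1. SeO2 and t-BuOOH then give tert-butyl (1R,5S)-7-exo-hydroxy-6-methylidene-2-oxobicyclo[3.2.1]oct-3-ene-1-carboxylate F2, and hydrogenation (H2, palladium on carbon, ethyl acetate) saturates both the enone alkene and, from the exo face, the exocyclic methylene. The fallback sets out from 9 and comes back at 13.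

3. Step 22. What may go wrong: poor facial selectivity, with the peracid attacking from the β face next to the C15–C16 bridge. Fallback: the oxygen is delivered in two polar steps with the opposite facial logic. Ketone 29 is treated with N-bromosuccinimide in THF–water, so that a bromonium ion formed on the more accessible face is opened by water at the tertiary C9 from the other face, giving the bromohydrin 11β-bromo-9α-hydroxy triacetate F3. Ag2O in CH2Cl2 then closes it with inversion at C11 to the 9α,11α-epoxide. The fallback sets out from 29 and comes back at 30.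

**Further compounds**

F0 | step 14 | none | none
F1 | step 7 | tert-butyl (1R,5S)-6-methylidene-2-oxobicyclo[3.2.1]oct-3-ene-1-carboxylate | CC(C)(C)OC(=O)[C@@]12C[C@@H](C=CC1=O)C(=C)C2
F2 | step 7 | tert-butyl (1R,5S)-7-exo-hydroxy-6-methylidene-2-oxobicyclo[3.2.1]oct-3-ene-1-carboxylate | CC(C)(C)OC(=O)[C@@]12C[C@@H](C=CC1=O)C(=C)[C@@H]2O
F3 | step 22 | 11β-bromo-9α-hydroxy triacetate (bromohydrin of 29) | CC(=O)O[C@H]1CC(C)(C)[C@H]2C(OC(C)=O)OC[C@@]34C[C@@H](C[C@H](Br)[C@]3(O)[C@]2(C)[C@H]1OC(C)=O)[C@@H](C)C4=O
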